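**Retrosynthetic overview**

1. Locants: ring C1–C14 (C14 = stereogenic CH; C1 = the CH2 between C14 and the Z-alkene C2=C3; Me on C3 and C11; CO2H on C7), side chain C15–C19. 29 ⇐ 28 (saponification) ⇐ 26: the single ring, the 14-membered carbocycle, is formed last, at C11–C12, by 9-BBN hydroboration of a vinyl group and intramolecular B-alkyl Suzuki coupling.
2. 26 ⇐ 25 + 7: an NHC–Cu-catalysed enantioselective SN2′ allylic substitution joins the C8 alkenylboronate to the achiral, linear C17 (E)-allylic phosphate through the C14–C15 bond, creates the only stereocentre and carries the E side-chain alkene over unchanged.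
3. Enabling feature: C14 is a methine between the alkenyl carbon C15 and the saturated C13–C12 link to the sp2 ring carbon C11. Read back as a vinyl group (C13=C12), this makes C14 the branch point of a 1,4-diene, the direct product of a γ-selective allylic substitution with the leaving group on C12, and makes C12 the boron partner for ring closure.
4. 25 ⇐ 24 + 13 by Horner–Wadsworth–Emmons olefination (C6=C7). 24 comes from neryl acetate (Z-C2=C3 from the pool, C1–C14 by copper-mediated propargylation, E-C13=C14 by trans-hydroalumination); 13 comes from pent-3-yn-1-ol (E-alkenyl iodide by hydrozirconation–iodination).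
5. 7 ⇐ prenyl bromide + propynylmagnesium bromide, then hydrozirconation–iodination and I–Li exchange/borylation.

Key step: step 15

Remark: the chiral sulfonate-bearing imidazolinium salt of step 15 is a catalyst taken as accessible in either enantiomeric form from (R,R)- or (S,S)-1,2-diphenylethylenediamine, and the enantiomer that delivers the alkenyl group to the face giving (9S)-26 is assumed to be used (9S in 26 corresponds to 8R in 28 and 29 only because the CIP ranking of the two ring arms changes on ring closure).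

**Step 1**
Reactants: 1 prenyl bromide (1-bromo-3-methylbut-2-ene); 2 prop-1-yn-1-ylmagnesium bromide
Product: 3 6-methylhept-5-en-2-yne
Conditions: CuI (5 mol %), THF, 0 °C → rt
Reagents that add atoms: none
Why: Copper-catalysed SN2 (α-selective) coupling of an alkynyl Grignard reagent with a primary allylic bromide should give the skipped enyne, with no stereo element involved.

**Step 2**
Reactants: 3 6-methylhept-5-en-2-yne
Product: 5 (2E)-2-iodo-6-methylhepta-2,5-diene, via alkenylzirconocene chloride 4 (not isolated)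
Conditions: Cp2Zr(H)Cl (1.5 equiv), THF, rt → 40 °C; then I2, 0 °C
Reagents that add atoms: iodine II
Why: Hydrozirconation–iodination: syn addition of Zr–H to the 2-alkyne, equilibrated by the slight excess of hydride so that zirconium sits on the less hindered methyl-bearing carbon, followed by stereoretentive iodinolysis should place iodine trans to the chain, while the trisubstituted alkene is too hindered to react.

**Step 3**
Reactants: 5 (2E)-2-iodo-6-methylhepta-2,5-diene
Product: 7 2-[(2Z)-6-methylhepta-2,5-dien-2-yl]-4,4,5,5-tetramethyl-1,3,2-dioxaborolane, via alkenyllithium 6 (not isolated)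
Conditions: t-BuLi (2.1 equiv), Et2O, −78 °C; then i-PrOB(pin), −78 °C → rt; HCl/Et2O
Reagents that add atoms: 2-isopropoxy-4,4,5,5-tetramethyl-1,3,2-dioxaborolane CC(C)OB1OC(C)(C)C(C)(C)O1
Why: Iodine–lithium exchange gives an alkenyllithium that is configurationally stable at −78 °C and is borylated with retention, so boron ends trans to the chain (formally 2Z because carbon outranks boron).

**Step 4**
Reactants: 8 pent-3-yn-1-ol
Product: 9 5-bromopent-2-yne
Conditions: CBr4, PPh3, CH2Cl2, 0 °C
Reagents that add atoms: carbon tetrabromide BrC(Br)(Br)Br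
Why: Appel bromination converts the primary alcohol into the bromide by SN2 displacement of the alkoxyphosphonium under neutral conditions.

**Step 5**
Reactants: 9 5-bromopent-2-yne
Product: 11 (2E)-5-bromo-2-iodopent-2-ene, via alkenylzirconocene chloride 10 (not isolated)
Conditions: Cp2Zr(H)Cl (1.5 equiv), THF, rt; then I2, 0 °C
Reagents that add atoms: iodine II
Why: Hydrozirconation–iodination as in step 2 should put zirconium, and then iodine, on the methyl-bearing alkyne carbon trans to the chain, the primary alkyl bromide being tolerated by the zirconium hydride at room temperature.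

**Step 6**
Reactants: 11 (2E)-5-bromo-2-iodopent-2-ene; 12 methyl 2-(diethoxyphosphoryl)acetate
Product: 13 methyl (5E)-2-(diethoxyphosphoryl)-6-iodohept-5-enoate (racemic at C-2)
Conditions: NaH, DMF, 0 → 50 °C (12 in excess)
Reagents that add atoms: none
Why: SN2 C-alkylation of the sodium phosphonoacetate carbanion with the primary bromide should leave the alkenyl iodide untouched, and the new α-centre is destroyed in step 14.

**Step 7**
Reactants: 14 neryl acetate [(2Z)-3,7-dimethylocta-2,6-dien-1-yl acetate]
Product: 16 (2Z)-3-methyl-6-oxohex-2-en-1-yl acetate, via secondary ozonide 15 (not isolated)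
Conditions: O3 (1.0 equiv), CH2Cl2, −78 °C; then Me2S, −78 °C → rt
Reagents that add atoms: ozone [O-][O+]=O
Why: Chemoselective ozonolysis with reductive work-up: the electron-rich distal trisubstituted alkene should react faster than the 2,3-alkene deactivated by the allylic acetate, so the Z-alkene is kept.

**Step 8**
Reactants: 16 (2Z)-3-methyl-6-oxohex-2-en-1-yl acetate
Product: 18 (2Z)-6,6-dimethoxy-3-methylhex-2-en-1-ol, via acetal acetate 17 (not isolated)
Conditions: HC(OMe)3, PPTS (cat.), MeOH, rt; then K2CO3, rt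
Reagents that add atoms: trimethyl orthoformate COC(OC)OC
Why: Acid-catalysed acetalisation followed in the same pot by base-catalysed methanolysis of the acetate masks the aldehyde and frees the allylic alcohol without touching the Z-alkene.

**Step 9**
Reactants: 18 (2Z)-6,6-dimethoxy-3-methylhex-2-en-1-ol
Product: 19 (2Z)-1-bromo-6,6-dimethoxy-3-methylhex-2-ene
Conditions: CBr4, PPh3, 2,6-lutidine, CH2Cl2, −20 °C; used directly
Reagents that add atoms: carbon tetrabromide BrC(Br)(Br)Br
Why: Buffered Appel bromination should give the primary allylic bromide by SN2 without acetal cleavage, and low temperature with immediate use limits Z→E isomerisation.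

**Step 10**
Reactants: 19 (2Z)-1-bromo-6,6-dimethoxy-3-methylhex-2-ene; 20 prop-2-yn-1-ol
Product: 21 (5Z)-9,9-dimethoxy-6-methylnon-5-en-2-yn-1-ol
Conditions: CuI (cat.), Cs2CO3, DMF, rt
Reagents that add atoms: none
Why: Copper-acetylide substitution of the primary allylic bromide (base-mediated propargyl–allyl coupling) should occur at the α-carbon with retention of the Z-alkene to give the skipped enynol.

**Step 11**
Reactants: 21 (5Z)-9,9-dimethoxy-6-methylnon-5-en-2-yn-1-ol
Product: 22 (2E,5Z)-9,9-dimethoxy-6-methylnona-2,5-dien-1-ol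
Conditions: LiAlH4, THF, 0 °C → reflux; aqueous NaOH work-up
Reagents that add atoms: none
Why: Hydroxyl-directed trans-hydroalumination of the propargylic alcohol and protonolysis on work-up give the E-allylic alcohol, while the isolated alkene and the acetal are inert to the hydride.

**Step 12**
Reactants: 22 (2E,5Z)-9,9-dimethoxy-6-methylnona-2,5-dien-1-ol
Product: 23 (2E,5Z)-9,9-dimethoxy-6-methylnona-2,5-dien-1-yl diethyl phosphate
Conditions: ClP(O)(OEt)2, Et3N, DMAP (cat.), CH2Cl2, 0 °C
Reagents that add atoms: diethyl chlorophosphate CCOP(=O)(Cl)OCC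
Why: O-Phosphorylation of the primary allylic alcohol installs the leaving group needed for the copper-catalysed substitution without affecting either alkene.

**Step 13**
Reactants: 23 (2E,5Z)-9,9-dimethoxy-6-methylnona-2,5-dien-1-yl diethyl phosphate
Product: 24 diethyl (2E,5Z)-6-methyl-9-oxonona-2,5-dien-1-yl phosphate
Conditions: PPTS (cat.), acetone/H2O, 40 °C
Reagents that add atoms: water O
Why: Mild acid-catalysed acetal hydrolysis should free the aldehyde while the primary allylic phosphate and the skipped diene survive.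

**Step 14**
Reactants: 24 diethyl (2E,5Z)-6-methyl-9-oxonona-2,5-dien-1-yl phosphate; 13 methyl (5E)-2-(diethoxyphosphoryl)-6-iodohept-5-enoate
Product: 25 methyl (2E,6Z,9E)-11-[(diethoxyphosphoryl)oxy]-2-[(3E)-4-iodopent-3-en-1-yl]-6-methylundeca-2,6,9-trienoate
Conditions: NaH, THF, 0 °C; then 24, 0 °C → rt
Reagents that add atoms: none
Why: Horner–Wadsworth–Emmons olefination of an α-alkyl phosphonoacetate with an unbranched aldehyde favours the E enoate (ester trans to the aldehyde-derived chain, as required at C6=C7), and carbonyl addition should be much faster than alkylation of the carbanion by the allylic phosphate.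

**Step 15**
Reactants: 25 linear (E)-allylic phosphate; 7 alkenyl–B(pin)
Product: 26 methyl (2E,6Z,9S,10E)-9-ethenyl-2-[(3E)-4-iodopent-3-en-1-yl]-6,10,14-trimethylpentadeca-2,6,10,13-tetraenoate
Conditions: CuCl (5 mol %), chiral sulfonate-bearing imidazolinium salt (5.5 mol %), NaOMe (1.5 equiv), 7 (1.5 equiv), THF, 22 °C
Reagents that add atoms: none
Why: Methoxide turns 7 into a borate that hands its alkenyl group with retention to the chiral NHC–Cu(I) centre, and this alkenylcopper adds to the γ-carbon C14 of the E-allylic phosphate anti to the leaving group to give a Cu(III) allyl species, whose reductive elimination forms the C14–C15 bond and leaves the alkene at C13=C12. The closest known reaction type is the NHC–Cu-catalysed enantioselective allylic substitution of E-disubstituted allylic phosphates with alkenyl–B(pin) reagents, α-substituted ones included, which gives 1,4-dienes with a tertiary stereocentre. No ring is closed here; the step releases the vinyl group through which the 14-membered ring is closed in step 16. The new stereocentre C14 is under catalyst control: the sulfonate-bridged NHC–Cu complex differentiates the enantiotopic faces of the achiral alkene, and the ligand enantiomer is chosen for the 9S product. The step needs γ- over α-selectivity and retention of the alkenyl geometry, which the phosphate leaving group with the bidentate sulfonate–NHC ligand and the stereoretentive transmetallation and reductive elimination should secure. It also needs chemoselectivity, and the alkenyl iodide and the trisubstituted enoate should be inert to the alkenylcopper at room temperature while the methyl ester is matched to the methoxide base.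

**Step 16**
Reactants: 26 seco vinyl/alkenyl iodide
Product: 28 methyl (1E,5Z,8R,11E)-5,11-dimethyl-8-[(2E)-6-methylhepta-2,5-dien-2-yl]cyclotetradeca-1,5,11-triene-1-carboxylate, via B-alkyl-9-BBN borane 27 (not isolated)
Conditions: 9-BBN (1.3 equiv), THF, 0 °C → rt; then slow addition to PdCl2(dppf) (10 mol %), AsPh3, Cs2CO3, DMF/THF/H2O, 50 °C (2 mM)
Reagents that add atoms: none
Why: 9-BBN should hydroborate only the monosubstituted alkene (anti-Markovnikov), and intramolecular B-alkyl Suzuki–Miyaura coupling with the E-alkenyl iodide under high dilution closes the 14-membered ring at C11–C12 with retention of alkene geometry and without involving the stereocentre.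

**Step 17**
Reactants: 28 macrocyclic methyl ester
Product: 29 (1E,5Z,8R,11E)-5,11-dimethyl-8-[(2E)-6-methylhepta-2,5-dien-2-yl]cyclotetradeca-1,5,11-triene-1-carboxylic acid (target)
Conditions: LiOH, THF/MeOH/H2O, 45 °C; then 1 M HCl
Reagents that add atoms: lithium hydroxide [Li+].[OH-]
Why: Saponification of the conjugated methyl ester should leave the thermodynamically preferred E-enoate and the remote, non-epimerisable C14 stereocentre unchanged.

**Compound list**

1 | prenyl bromide (1-bromo-3-methylbut-2-ene) | CC(C)=CCBr | starting material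
2 | prop-1-yn-1-ylmagnesium bromide | CC#C[Mg]Br | starting material
3 | 6-methylhept-5-en-2-yne | CC#CCC=C(C)C | intermediate
4 | chloridobis(cyclopentadienyl)[(2E)-6-methylhepta-2,5-dien-2-yl]zirconium | CC(C)=CC/C=C(\C)[Zr](Cl)(C1C=CC=C1)C1C=CC=C1 | intermediate
5 | (2E)-2-iodo-6-methylhepta-2,5-diene | CC(C)=CC/C=C(\C)I | intermediate
6 | [(2Z)-6-methylhepta-2,5-dien-2-yl]lithium (Li trans to the chain) | CC(C)=CC/C=C(\C)[Li] | intermediate
7 | 2-[(2Z)-6-methylhepta-2,5-dien-2-yl]-4,4,5,5-tetramethyl-1,3,2-dioxaborolane (B trans to the chain) | CC(C)=CC/C=C(\C)B1OC(C)(C)C(C)(C)O1 | intermediate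
8 | pent-3-yn-1-ol | CC#CCCO | starting material
9 | 5-bromopent-2-yne | CC#CCCBr | intermediate
10 | [(2E)-5-bromopent-2-en-2-yl]chloridobis(cyclopentadienyl)zirconium | BrCC/C=C(\C)[Zr](Cl)(C1C=CC=C1)C1C=CC=C1 | intermediate
11 | (2E)-5-bromo-2-iodopent-2-ene | BrCC/C=C(\C)I | intermediate
12 | methyl 2-(diethoxyphosphoryl)acetate | COC(=O)CP(=O)(OCC)OCC | starting material
13 | methyl (5E)-2-(diethoxyphosphoryl)-6-iodohept-5-enoate (racemic at C-2) | COC(=O)C(CC/C=C(\C)I)P(=O)(OCC)OCC | intermediate
14 | neryl acetate, (2Z)-3,7-dimethylocta-2,6-dien-1-yl acetate | CC(=O)OC/C=C(/C)CCC=C(C)C | starting material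
15 | (2Z)-5-(5,5-dimethyl-1,2,4-trioxolan-3-yl)-3-methylpent-2-en-1-yl acetate | CC(=O)OC/C=C(/C)CCC1OOC(C)(C)O1 | intermediate
16 | (2Z)-3-methyl-6-oxohex-2-en-1-yl acetate | CC(=O)OC/C=C(/C)CCC=O | intermediate
17 | (2Z)-6,6-dimethoxy-3-methylhex-2-en-1-yl acetate | CC(=O)OC/C=C(/C)CCC(OC)OC | intermediate
18 | (2Z)-6,6-dimethoxy-3-methylhex-2-en-1-ol | OC/C=C(/C)CCC(OC)OC | intermediate
19 | (2Z)-1-bromo-6,6-dimethoxy-3-methylhex-2-ene | BrC/C=C(/C)CCC(OC)OC | intermediate
20 | prop-2-yn-1-ol | C#CCO | starting material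
21 | (5Z)-9,9-dimethoxy-6-methylnon-5-en-2-yn-1-ol | OCC#CC/C=C(/C)CCC(OC)OC | intermediate
22 | (2E,5Z)-9,9-dimethoxy-6-methylnona-2,5-dien-1-ol | OC/C=C/C/C=C(/C)CCC(OC)OC | intermediate
23 | (2E,5Z)-9,9-dimethoxy-6-methylnona-2,5-dien-1-yl diethyl phosphate | CCOP(=O)(OCC)OC/C=C/C/C=C(/C)CCC(OC)OC | intermediate
24 | diethyl (2E,5Z)-6-methyl-9-oxonona-2,5-dien-1-yl phosphate | CCOP(=O)(OCC)OC/C=C/C/C=C(/C)CCC=O | intermediate
25 | methyl (2E,6Z,9E)-11-[(diethoxyphosphoryl)oxy]-2-[(3E)-4-iodopent-3-en-1-yl]-6-methylundeca-2,6,9-trienoate | CCOP(=O)(OCC)OC/C=C/C/C=C(/C)CC/C=C(/C(=O)OC)CC/C=C(\C)I | intermediate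
26 | methyl (2E,6Z,9S,10E)-9-ethenyl-2-[(3E)-4-iodopent-3-en-1-yl]-6,10,14-trimethylpentadeca-2,6,10,13-tetraenoate | CC(C)=CC/C=C(\C)[C@H](C=C)C/C=C(/C)CC/C=C(/C(=O)OC)CC/C=C(\C)I | intermediate
27 | methyl (2E,6Z,9R,10E)-9-[2-(9-borabicyclo[3.3.1]nonan-9-yl)ethyl]-2-[(3E)-4-iodopent-3-en-1-yl]-6,10,14-trimethylpentadeca-2,6,10,13-tetraenoate | CC(C)=CC/C=C(\C)[C@H](CCB1C2CCCC1CCC2)C/C=C(/C)CC/C=C(/C(=O)OC)CC/C=C(\C)I | intermediate
28 | methyl (1E,5Z,8R,11E)-5,11-dimethyl-8-[(2E)-6-methylhepta-2,5-dien-2-yl]cyclotetradeca-1,5,11-triene-1-carboxylate | CC(C)=CC/C=C(\C)[C@H]1C/C=C(/C)CC/C=C(/C(=O)OC)CC/C=C(\C)CC1 | intermediate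
29 | (1E,5Z,8R,11E)-5,11-dimethyl-8-[(2E)-6-methylhepta-2,5-dien-2-yl]cyclotetradeca-1,5,11-triene-1-carboxylic acid | CC(C)=CC/C=C(\C)[C@H]1C/C=C(/C)CC/C=C(/C(=O)O)CC/C=C(\C)CC1 | target

**Totals**

Total step count: 17. Longest linear sequence: 11 steps (steps 7–17, from neryl acetate 14).

**Steps most likely to fail**

Step 15. The process at risk is enantiofacial discrimination for an allylic phosphate whose γ-substituent is only an unbranched CH2 group; α-substitution may also compete, and boron-to-copper transfer of the α-methyl alkenyl group may be slow. The fallback moves stereocontrol to a reagent-controlled epoxidation and a stereospecific SN2 epoxide opening. It sets out from dienol 22 (with iodide 5) and comes back at 26. Dienol 22 would be epoxidised under Sharpless conditions (Ti(OiPr)4, D-(−)-diethyl tartrate, t-BuOOH, 4 Å sieves, CH2Cl2, −20 °C) to [(2R,3R)-3-[(2Z)-6,6-dimethoxy-3-methylhex-2-en-1-yl]oxiran-2-yl]methanol F1. Iodide 5 would be taken through alkenyllithium 6 and Me2AlCl to dimethyl[(2E)-6-methylhepta-2,5-dien-2-yl]alumane F2. This alane (excess, CH2Cl2/hexane, −78 → 0 °C) should open the epoxy alcohol at C-3 with inversion, as trialkyl- and alkynylalanes do, to give (2S,3R,4E)-3-[(2Z)-6,6-dimethoxy-3-methylhex-2-en-1-yl]-4,8-dimethylnona-4,7-diene-1,2-diol F3. Acetal hydrolysis (AcOH, THF/H2O) would give (4Z,7R,8S)-8,9-dihydroxy-4-methyl-7-[(2E)-6-methylhepta-2,5-dien-2-yl]non-4-enal F4. Horner–Wadsworth–Emmons olefination with 13 (LiCl, DBU, MeCN) would give methyl (2E,6Z,9R,10E)-9-[(1S)-1,2-dihydroxyethyl]-2-[(3E)-4-iodopent-3-en-1-yl]-6,10,14-trimethylpentadeca-2,6,10,13-tetraenoate F5. Garegg–Samuelsson deoxygenation of the terminal 1,2-diol (PPh3, I2, imidazole, toluene, 80 °C) would turn it into the vinyl group and return 26.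

Step 16. The process at risk is ring closure itself: oligomerisation, protodeboronation or β-hydride elimination may outrun transmetallation and reductive elimination across the forming 14-membered ring. The fallback makes the C11–C12 bond intermolecularly and closes the ring at C6=C7 by a macrocyclic olefination. It sets out from acetal phosphate 23 (with 7 and 13) and comes back at 28. Under the conditions of step 15, 23 and 7 would give (4Z,7S,8E)-7-ethenyl-1,1-dimethoxy-4,8,12-trimethyltrideca-4,8,11-triene F6. Hydroboration with 9-BBN would give 9-[(3R,4E)-3-[(2Z)-6,6-dimethoxy-3-methylhex-2-en-1-yl]-4,8-dimethylnona-4,7-dien-1-yl]-9-borabicyclo[3.3.1]nonane F7. Suzuki–Miyaura coupling of this borane with alkenyl iodide 13 (PdCl2(dppf), AsPh3, Cs2CO3, DMF/H2O) would give methyl (5E,9R,10E)-2-(diethoxyphosphoryl)-9-[(2Z)-6,6-dimethoxy-3-methylhex-2-en-1-yl]-6,10,14-trimethylpentadeca-5,10,13-trienoate F8. Acetal hydrolysis (PPTS, acetone/H2O) would give methyl (5E,9R,10E)-2-(diethoxyphosphoryl)-6,10,14-trimethyl-9-[(2Z)-3-methyl-6-oxohex-2-en-1-yl]pentadeca-5,10,13-trienoate F9. Intramolecular Horner–Wadsworth–Emmons olefination (LiCl, DBU, MeCN, high dilution) would then close the ring and return 28.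

Step 10. The process at risk is regiocontrol and geometric integrity: the copper acetylide may attack the tertiary γ-terminus, and reversible ionisation of the allylic bromide may erode the Z-alkene. The fallback builds the E-alkene by syn-hydrozirconation of a terminal alkyne and joins it by a palladium-catalysed alkenyl–allyl (Negishi-type) coupling, which is known to retain allyl geometry; it replaces steps 10 and 11. It sets out from bromide 19 and comes back at 22. tert-Butyldimethyl(prop-2-yn-1-yloxy)silane and Cp2Zr(H)Cl would give [(1E)-3-{[tert-butyl(dimethyl)silyl]oxy}prop-1-en-1-yl]chloridobis(cyclopentadienyl)zirconium F10. Coupling of this alkenylzirconocene with 19 (Pd(PPh3)4, 5 mol %, THF, rt) would give tert-butyl{[(2E,5Z)-9,9-dimethoxy-6-methylnona-2,5-dien-1-yl]oxy}dimethylsilane F11. Desilylation with Bu4NF in THF would return 22.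

**Further compounds**

F1 | step 15 | [(2R,3R)-3-[(2Z)-6,6-dimethoxy-3-methylhex-2-en-1-yl]oxiran-2-yl]methanol | OC[C@H]1O[C@@H]1C/C=C(/C)CCC(OC)OC
F2 | step 15 | dimethyl[(2E)-6-methylhepta-2,5-dien-2-yl]alumane | CC(C)=CC/C=C(\C)[Al](C)C
F3 | step 15 | (2S,3R,4E)-3-[(2Z)-6,6-dimethoxy-3-methylhex-2-en-1-yl]-4,8-dimethylnona-4,7-diene-1,2-diol | CC(C)=CC/C=C(\C)[C@H]([C@H](O)CO)C/C=C(/C)CCC(OC)OC
F4 | step 15 | (4Z,7R,8S)-8,9-dihydroxy-4-methyl-7-[(2E)-6-methylhepta-2,5-dien-2-yl]non-4-enal | CC(C)=CC/C=C(\C)[C@H]([C@H](O)CO)C/C=C(/C)CCC=O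
F5 | step 15 | methyl (2E,6Z,9R,10E)-9-[(1S)-1,2-dihydroxyethyl]-2-[(3E)-4-iodopent-3-en-1-yl]-6,10,14-trimethylpentadeca-2,6,10,13-tetraenoate | CC(C)=CC/C=C(\C)[C@H]([C@H](O)CO)C/C=C(/C)CC/C=C(/C(=O)OC)CC/C=C(\C)I
F6 | step 16 | (4Z,7S,8E)-7-ethenyl-1,1-dimethoxy-4,8,12-trimethyltrideca-4,8,11-triene | CC(C)=CC/C=C(\C)[C@H](C=C)C/C=C(/C)CCC(OC)OC
F7 | step 16 | 9-[(3R,4E)-3-[(2Z)-6,6-dimethoxy-3-methylhex-2-en-1-yl]-4,8-dimethylnona-4,7-dien-1-yl]-9-borabicyclo[3.3.1]nonane | CC(C)=CC/C=C(\C)[C@H](CCB1C2CCCC1CCC2)C/C=C(/C)CCC(OC)OC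
F8 | step 16 | methyl (5E,9R,10E)-2-(diethoxyphosphoryl)-9-[(2Z)-6,6-dimethoxy-3-methylhex-2-en-1-yl]-6,10,14-trimethylpentadeca-5,10,13-trienoate (epimers at C-2) | CC(C)=CC/C=C(\C)[C@H](CC/C(C)=C/CCC(C(=O)OC)P(=O)(OCC)OCC)C/C=C(/C)CCC(OC)OC
F9 | step 16 | methyl (5E,9R,10E)-2-(diethoxyphosphoryl)-6,10,14-trimethyl-9-[(2Z)-3-methyl-6-oxohex-2-en-1-yl]pentadeca-5,10,13-trienoate (epimers at C-2) | CC(C)=CC/C=C(\C)[C@H](CC/C(C)=C/CCC(C(=O)OC)P(=O)(OCC)OCC)C/C=C(/C)CCC=O
F10 | step 10 | [(1E)-3-{[tert-butyl(dimethyl)silyl]oxy}prop-1-en-1-yl]chloridobis(cyclopentadienyl)zirconium | CC(C)(C)[Si](C)(C)OC/C=C/[Zr](Cl)(C1C=CC=C1)C1C=CC=C1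
F11 | step 10 | tert-butyl{[(2E,5Z)-9,9-dimethoxy-6-methylnona-2,5-dien-1-yl]oxy}dimethylsilane | CC(C)(C)[Si](C)(C)OC/C=C/C/C=C(/C)CCC(OC)OC
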